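**Strategy.** The cyclohexane is cut into two three-carbon arcs: C(CH3)(OH)–CHCl–CH2 and CH(OH)–CH(O-angeloyl)–CH(side chain). The first arc is the α′, carbonyl and α carbons of a β-keto ester, the second is C1–C3 of an enal. One amine-catalysed Michael/aldol-condensation annulation therefore joins CH2 to the side-chain-bearing carbon and the methyl-bearing carbon to the future secondary carbinol carbon, closing the ring and fixing its absolute configuration. The precursors are a silyl-capped enynal and tert-butyl 3-oxopentanoate; the product is a 5-alkynyl-2-methylcyclohexenone. Enone transposition, α′-oxygenation, hydroxyl-directed epoxidation and chloride opening then dress the ring, while the alkyne is grown into the dienyl side chain.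

Key step: step 2

Assumption: 1, 2, 4, 13, 16 and all catalysts and ligands are taken as purchasable, and the ligand enantiomer in step 9 is the one that delivers the (S)-carbinol.

Step 1
Reactants: 1 3-(trimethylsilyl)prop-2-ynal; 2 (triphenylphosphoranylidene)acetaldehyde
Product: 3 (2E)-5-(trimethylsilyl)pent-2-en-4-ynal
Conditions: CH2Cl2, 0 °C to rt
Reagents that add atoms: none
Why: Wittig olefination with the formyl-stabilised ylide should give the (E)-enal and stop after one homologation, because the ynal is the more electrophilic aldehyde.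

Step 2
Reactants: 3 (2E)-5-(trimethylsilyl)pent-2-en-4-ynal; 4 tert-butyl 3-oxopentanoate
Product: 7 (5R)-2-methyl-5-[(trimethylsilyl)ethynyl]cyclohex-2-en-1-one, via Michael adduct 5 (not isolated), via cyclohexenone tert-butyl ester 6 (not isolated)
Conditions: (S)-2-{bis[3,5-bis(trifluoromethyl)phenyl][(trimethylsilyl)oxy]methyl}pyrrolidine (10 mol%), toluene, rt; then TsOH·H2O (20 mol%), 80 °C, same flask
Reagents that add atoms: none
Why: Iminium-ion activation of 3 lets the doubly activated carbon of 4 add to the enal β-carbon (first ring bond, future ring CH2 to the alkynyl-bearing carbon); acid then drives a 6-(enolendo)-exo-trig aldol of the ethyl-ketone α-carbon onto the aldehyde (second ring bond, methyl-bearing carbon to the former formyl carbon), followed by dehydration, loss of isobutene and decarboxylation. The closest known reaction type is the amine-catalysed Michael/aldol-condensation [3+3] annulation of β-keto esters with enals, an organocatalytic Robinson-type cyclohexenone synthesis. The only new stereocentre, the alkynyl-bearing carbon, is set by the catalyst: its diaryl(silyloxy)methyl group shields one face of the (E)-iminium ion, so the nucleophile should enter from the other face and give the (R) configuration. The step needs 1,4- rather than 1,6-addition, which the silyl cap on the alkyne terminus secures, and a single aldol regiochemistry, which is secured because only the ethyl-ketone α-carbon can reach the aldehyde through a six-membered transition state.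

Step 3
Reactants: 7 (5R)-2-methyl-5-[(trimethylsilyl)ethynyl]cyclohex-2-en-1-one
Product: 8 (1R,4R,6R)-4-ethynyl-1-methyl-7-oxabicyclo[4.1.0]heptan-2-one
Conditions: H2O2 (30% aq.), NaOH, MeOH, 0 °C to rt
Reagents that add atoms: hydrogen peroxide, OO
Why: Weitz–Scheffer (nucleophilic) epoxidation of the enone should occur anti to the alkynyl group while the alkaline methanol also cleaves the C–Si bond; both oxirane stereocentres are erased in steps 4 and 6, so the facial outcome is not critical.

Step 4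
Reactants: 8 (1R,4R,6R)-4-ethynyl-1-methyl-7-oxabicyclo[4.1.0]heptan-2-one
Product: 9 (1R,5S)-5-ethynyl-2-methylcyclohex-2-en-1-ol
Conditions: N2H4·H2O, AcOH (cat.), MeOH, 0 °C to rt
Reagents that add atoms: none
Why: Wharton transposition: the epoxy hydrazone fragments with loss of N2, which moves the oxygen to the former formyl carbon and the double bond to the methyl-bearing carbon and the future chlorine-bearing carbon.

Step 5
Reactants: 9 (1R,5S)-5-ethynyl-2-methylcyclohex-2-en-1-ol
Product: 10 (1R,5S)-2-methyl-5-[1-(triethylsilyl)ethenyl]cyclohex-2-en-1-ol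
Conditions: [Cp*Ru(MeCN)3]PF6 (3 mol%), Et3SiH, CH2Cl2, 0 °C
Reagents that add atoms: triethylsilane, CC[SiH](CC)CC
Why: Cationic ruthenium-catalysed hydrosilylation of a terminal alkyne is Markovnikov-selective (silicon to the internal carbon) and tolerates free hydroxyl groups, so it should give the 1,1-disubstituted vinylsilane that carries the future exocyclic methylene.

Step 6
Reactants: 10 (1R,5S)-2-methyl-5-[1-(triethylsilyl)ethenyl]cyclohex-2-en-1-ol
Product: 11 (5S)-2-methyl-5-[1-(triethylsilyl)ethenyl]cyclohex-2-en-1-one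
Conditions: MnO2 (activated, excess), CH2Cl2, rt
Reagents that add atoms: none
Why: Chemoselective allylic oxidation gives the transposed enone, whose α′-methylene is the carbon that must carry the ring ester, and it deactivates the ring alkene before the electrophilic iodination.

Step 7
Reactants: 11 (5S)-2-methyl-5-[1-(triethylsilyl)ethenyl]cyclohex-2-en-1-one
Product: 12 (5S)-5-(1-iodoethenyl)-2-methylcyclohex-2-en-1-one
Conditions: N-iodosuccinimide, (CF3)2CHOH, 0 °C
Reagents that add atoms: N-iodosuccinimide, O=C1CCC(=O)N1I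
Why: ipso-Iododesilylation of the vinylsilane (β-silyl cation, loss of silicon) should give the 2-iodoalkene, while the electron-poor enone alkene stays untouched.

Step 8
Reactants: 13 4-methylpent-3-en-1-ol
Product: 14 4-methylpent-3-enal
Conditions: TEMPO (10 mol%), PhI(OAc)2, CH2Cl2, rt; used without purification
Reagents that add atoms: none
Why: Oxoammonium-mediated oxidation of the primary alcohol stops at the aldehyde under near-neutral conditions, which limits migration of the β,γ-alkene into conjugation.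

Step 9
Reactants: 12 (5S)-5-(1-iodoethenyl)-2-methylcyclohex-2-en-1-one; 14 4-methylpent-3-enal
Product: 15 (5S)-5-[(3S)-3-hydroxy-6-methylhepta-1,5-dien-2-yl]-2-methylcyclohex-2-en-1-one
Conditions: CrCl2, NiCl2 (cat.), chiral oxazoline–sulfonamide ligand, Et3N, THF, rt
Reagents that add atoms: none
Why: Nozaki–Hiyama–Kishi coupling: nickel activates the C–I bond, the alkenylchromium species adds only to the aldehyde and not to the enone, and the chromium-bound chiral ligand should favour the (S)-allylic alcohol by reagent control.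

Step 10
Reactants: 15 (5S)-5-[(3S)-3-hydroxy-6-methylhepta-1,5-dien-2-yl]-2-methylcyclohex-2-en-1-one; 16 (2Z)-2-methylbut-2-enoic acid (angelic acid)
Product: 17 (3S)-6-methyl-2-[(1S)-4-methyl-5-oxocyclohex-3-en-1-yl]hepta-1,5-dien-3-yl (2Z)-2-methylbut-2-enoate
Conditions: 16, 2,4,6-trichlorobenzoyl chloride, Et3N, toluene, rt; then 15, DMAP, rt
Reagents that add atoms: none
Why: Yamaguchi esterification through the mixed anhydride acylates the hindered allylic alcohol at room temperature, where the (Z)-alkene of the angeloyl group should not isomerise to the tiglate.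

Step 11
Reactants: 17 (3S)-6-methyl-2-[(1S)-4-methyl-5-oxocyclohex-3-en-1-yl]hepta-1,5-dien-3-yl (2Z)-2-methylbut-2-enoate
Product: 18 (3S)-2-[(1R,6R)-6-hydroxy-4-methyl-5-oxocyclohex-3-en-1-yl]-6-methylhepta-1,5-dien-3-yl (2Z)-2-methylbut-2-enoate
Conditions: LiN(SiMe3)2, THF, −78 °C; 2-(phenylsulfonyl)-3-phenyloxaziridine, −78 °C; AcOH quench
Reagents that add atoms: 2-(phenylsulfonyl)-3-phenyloxaziridine, O=S(=O)(N1OC1c1ccccc1)c1ccccc1
Why: Kinetic deprotonation gives the cross-conjugated α′-enolate, which the oxaziridine should hydroxylate on the face anti to the adjacent side chain, so the new carbinol is trans to it.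

Step 12
Reactants: 18 (3S)-2-[(1R,6R)-6-hydroxy-4-methyl-5-oxocyclohex-3-en-1-yl]-6-methylhepta-1,5-dien-3-yl (2Z)-2-methylbut-2-enoate; 16 (2Z)-2-methylbut-2-enoic acid
Product: 19 (3S)-6-methyl-2-[(1R,6S)-4-methyl-6-{[(2Z)-2-methylbut-2-enoyl]oxy}-5-oxocyclohex-3-en-1-yl]hepta-1,5-dien-3-yl (2Z)-2-methylbut-2-enoate
Conditions: PPh3, DIAD, toluene, 0 °C to rt
Reagents that add atoms: none
Why: Mitsunobu esterification of the α-hydroxy ketone proceeds by SN2 displacement of the oxyphosphonium group by angelate, which inverts the carbinol and places the ring ester cis to the side chain.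

Step 13
Reactants: 19 (3S)-6-methyl-2-[(1R,6S)-4-methyl-6-{[(2Z)-2-methylbut-2-enoyl]oxy}-5-oxocyclohex-3-en-1-yl]hepta-1,5-dien-3-yl (2Z)-2-methylbut-2-enoate
Product: 20 (3S)-2-[(1R,5R,6S)-5-hydroxy-4-methyl-6-{[(2Z)-2-methylbut-2-enoyl]oxy}cyclohex-3-en-1-yl]-6-methylhepta-1,5-dien-3-yl (2Z)-2-methylbut-2-enoate
Conditions: NaBH4, CeCl3·7H2O, MeOH, −78 °C
Reagents that add atoms: none
Why: Luche 1,2-reduction: hydride should attack anti to the pseudo-axial ester on the neighbouring carbon, giving the allylic alcohol cis to the ester and to the side chain, as in the reduction of 5-substituted 2-methylcyclohexenones to the cis alcohols.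

Step 14
Reactants: 20 (3S)-2-[(1R,5R,6S)-5-hydroxy-4-methyl-6-{[(2Z)-2-methylbut-2-enoyl]oxy}cyclohex-3-en-1-yl]-6-methylhepta-1,5-dien-3-yl (2Z)-2-methylbut-2-enoate
Product: 21 (3S)-2-[(1S,2S,3S,4R,6R)-2-hydroxy-1-methyl-3-{[(2Z)-2-methylbut-2-enoyl]oxy}-7-oxabicyclo[4.1.0]heptan-4-yl]-6-methylhepta-1,5-dien-3-yl (2Z)-2-methylbut-2-enoate
Conditions: VO(acac)2 (5 mol%), t-BuOOH, CH2Cl2, 0 °C
Reagents that add atoms: tert-butyl hydroperoxide, CC(C)(C)OO
Why: Vanadium-catalysed epoxidation is directed by the allylic hydroxyl group, so the oxirane should form syn to it and only at the ring alkene, leaving the two side-chain alkenes (no free hydroxyl) untouched.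

Step 15
Reactants: 21 (3S)-2-[(1S,2S,3S,4R,6R)-2-hydroxy-1-methyl-3-{[(2Z)-2-methylbut-2-enoyl]oxy}-7-oxabicyclo[4.1.0]heptan-4-yl]-6-methylhepta-1,5-dien-3-yl (2Z)-2-methylbut-2-enoate
Product: 22 (3S)-2-[(1R,2S,3S,4S,5S)-5-chloro-3,4-dihydroxy-4-methyl-2-{[(2Z)-2-methylbut-2-enoyl]oxy}cyclohexyl]-6-methylhepta-1,5-dien-3-yl (2Z)-2-methylbut-2-enoate
Conditions: TiCl(OiPr)3, CH2Cl2, −20 to 0 °C
Reagents that add atoms: chlorotitanium triisopropoxide, CC(C)O[Ti](Cl)(OC(C)C)OC(C)C
Why: Titanium bound to the neighbouring alkoxide directs external chloride to the distal secondary oxirane carbon with inversion (trans-diaxial Fürst–Plattner opening through the chair that keeps the side chain equatorial), so chlorine ends trans to the tertiary hydroxyl, which stays cis to the secondary one.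

Step 16
Reactants: 22 (3S)-2-[(1R,2S,3S,4S,5S)-5-chloro-3,4-dihydroxy-4-methyl-2-{[(2Z)-2-methylbut-2-enoyl]oxy}cyclohexyl]-6-methylhepta-1,5-dien-3-yl (2Z)-2-methylbut-2-enoate
Product: 23 (2S)-1-[(2S)-3,3-dimethyloxiran-2-yl]-3-[(1R,2S,3S,4S,5S)-5-chloro-3,4-dihydroxy-4-methyl-2-{[(2Z)-2-methylbut-2-enoyl]oxy}cyclohexyl]but-3-en-2-yl (2Z)-2-methylbut-2-enoate (target)
Conditions: 1,2:4,5-di-O-isopropylidene-β-L-erythro-2,3-hexodiulo-2,6-pyranose (L-fructose-derived ketone, 30 mol%), Oxone (2KHSO5·KHSO4·K2SO4), NaHCO3 buffer (about pH 8), Bu4NHSO4, MeCN–aqueous Na2EDTA, 0 °C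
Reagents that add atoms: potassium peroxymonosulfate, [K+].[O-]S(=O)(=O)OO
Why: Shi epoxidation: the chiral dioxirane should epoxidise the electron-rich trisubstituted alkene through a spiro transition state, this ketone enantiomer giving the (S)-oxirane, while the hindered 1,1-disubstituted alkene and the electron-poor angelates should not react and the near-neutral buffer spares the chlorohydrin.

**Compound list**

1 | 3-(trimethylsilyl)prop-2-ynal | C[Si](C)(C)C#CC=O | starting material
2 | (triphenylphosphoranylidene)acetaldehyde | O=CC=P(c1ccccc1)(c1ccccc1)c1ccccc1 | starting material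
3 | (2E)-5-(trimethylsilyl)pent-2-en-4-ynal | C[Si](C)(C)C#C/C=C/C=O | intermediate
4 | tert-butyl 3-oxopentanoate | CCC(=O)CC(=O)OC(C)(C)C | starting material
5 | tert-butyl (3R)-3-(2-oxoethyl)-2-propanoyl-5-(trimethylsilyl)pent-4-ynoate (Michael adduct, both C2 epimers) | C[Si](C)(C)C#C[C@H](CC=O)C(C(=O)CC)C(=O)OC(C)(C)C | intermediate
6 | tert-butyl (6R)-3-methyl-2-oxo-6-[(trimethylsilyl)ethynyl]cyclohex-3-ene-1-carboxylate (both C1 epimers) | C[Si](C)(C)C#C[C@H]1C(C(=O)OC(C)(C)C)C(=O)C(C)=CC1 | intermediate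
7 | (5R)-2-methyl-5-[(trimethylsilyl)ethynyl]cyclohex-2-en-1-one | C[Si](C)(C)C#C[C@H]1CC(=O)C(C)=CC1 | intermediate
8 | (1R,4R,6R)-4-ethynyl-1-methyl-7-oxabicyclo[4.1.0]heptan-2-one | C#C[C@H]1CC(=O)[C@]2(C)O[C@@H]2C1 | intermediate
9 | (1R,5S)-5-ethynyl-2-methylcyclohex-2-en-1-ol | C#C[C@H]1CC=C(C)[C@H](O)C1 | intermediate
10 | (1R,5S)-2-methyl-5-[1-(triethylsilyl)ethenyl]cyclohex-2-en-1-ol | C=C([Si](CC)(CC)CC)[C@H]1CC=C(C)[C@H](O)C1 | intermediate
11 | (5S)-2-methyl-5-[1-(triethylsilyl)ethenyl]cyclohex-2-en-1-one | C=C([Si](CC)(CC)CC)[C@H]1CC=C(C)C(=O)C1 | intermediate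
12 | (5S)-5-(1-iodoethenyl)-2-methylcyclohex-2-en-1-one | C=C(I)[C@H]1CC=C(C)C(=O)C1 | intermediate
13 | 4-methylpent-3-en-1-ol | CC(C)=CCCO | starting material
14 | 4-methylpent-3-enal | CC(C)=CCC=O | intermediate
15 | (5S)-5-[(3S)-3-hydroxy-6-methylhepta-1,5-dien-2-yl]-2-methylcyclohex-2-en-1-one | C=C([C@H](CC=C(C)C)O)[C@H]1CC=C(C)C(=O)C1 | intermediate
16 | (2Z)-2-methylbut-2-enoic acid (angelic acid) | C/C=C(/C)C(=O)O | starting material
17 | (3S)-6-methyl-2-[(1S)-4-methyl-5-oxocyclohex-3-en-1-yl]hepta-1,5-dien-3-yl (2Z)-2-methylbut-2-enoate | C=C([C@H](CC=C(C)C)OC(=O)/C(C)=C\C)[C@H]1CC=C(C)C(=O)C1 | intermediate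
18 | (3S)-2-[(1R,6R)-6-hydroxy-4-methyl-5-oxocyclohex-3-en-1-yl]-6-methylhepta-1,5-dien-3-yl (2Z)-2-methylbut-2-enoate | C=C([C@H](CC=C(C)C)OC(=O)/C(C)=C\C)[C@H]1CC=C(C)C(=O)[C@@H]1O | intermediate
19 | (3S)-6-methyl-2-[(1R,6S)-4-methyl-6-{[(2Z)-2-methylbut-2-enoyl]oxy}-5-oxocyclohex-3-en-1-yl]hepta-1,5-dien-3-yl (2Z)-2-methylbut-2-enoate | C=C([C@H](CC=C(C)C)OC(=O)/C(C)=C\C)[C@H]1CC=C(C)C(=O)[C@H]1OC(=O)/C(C)=C\C | intermediate
20 | (3S)-2-[(1R,5R,6S)-5-hydroxy-4-methyl-6-{[(2Z)-2-methylbut-2-enoyl]oxy}cyclohex-3-en-1-yl]-6-methylhepta-1,5-dien-3-yl (2Z)-2-methylbut-2-enoate | C=C([C@H](CC=C(C)C)OC(=O)/C(C)=C\C)[C@H]1CC=C(C)[C@@H](O)[C@H]1OC(=O)/C(C)=C\C | intermediate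
21 | (3S)-2-[(1S,2S,3S,4R,6R)-2-hydroxy-1-methyl-3-{[(2Z)-2-methylbut-2-enoyl]oxy}-7-oxabicyclo[4.1.0]heptan-4-yl]-6-methylhepta-1,5-dien-3-yl (2Z)-2-methylbut-2-enoate | C=C([C@H](CC=C(C)C)OC(=O)/C(C)=C\C)[C@H]1C[C@H]2O[C@@]2(C)[C@@H](O)[C@H]1OC(=O)/C(C)=C\C | intermediate
22 | (3S)-2-[(1R,2S,3S,4S,5S)-5-chloro-3,4-dihydroxy-4-methyl-2-{[(2Z)-2-methylbut-2-enoyl]oxy}cyclohexyl]-6-methylhepta-1,5-dien-3-yl (2Z)-2-methylbut-2-enoate | C=C([C@H](CC=C(C)C)OC(=O)/C(C)=C\C)[C@H]1C[C@H](Cl)[C@@](C)(O)[C@@H](O)[C@H]1OC(=O)/C(C)=C\C | intermediate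
23 | (2S)-1-[(2S)-3,3-dimethyloxiran-2-yl]-3-[(1R,2S,3S,4S,5S)-5-chloro-3,4-dihydroxy-4-methyl-2-{[(2Z)-2-methylbut-2-enoyl]oxy}cyclohexyl]but-3-en-2-yl (2Z)-2-methylbut-2-enoate | C=C([C@H](C[C@@H]1OC1(C)C)OC(=O)/C(C)=C\C)[C@H]1C[C@H](Cl)[C@@](C)(O)[C@@H](O)[C@H]1OC(=O)/C(C)=C\C | target

**Step count.** Total: 16 steps. Longest linear sequence: 15 steps (steps 1–7 and 9–16; step 8 prepares the aldehyde partner).

**Steps most likely to fail**

Step 12 (Mitsunobu inversion at the ring carbinol). The oxyphosphonium intermediate of the hindered α-hydroxy ketone may eliminate or enolise (loss of the ketol, epimerisation) instead of being displaced. The fallback replaces hydroxylation and redox condensation by halogenation and carboxylate displacement, sets out from 17 and returns at 19. Compound 17 would be converted with LiN(SiMe3)2 and Me3SiCl at −78 °C into the cross-conjugated silyl dienol ether (3S)-6-methyl-2-[(1S)-4-methyl-5-[(trimethylsilyl)oxy]cyclohexa-3,5-dien-1-yl]hepta-1,5-dien-3-yl (2Z)-2-methylbut-2-enoate F1. N-Bromosuccinimide at −78 °C should brominate it anti to the side chain, faster than it attacks the prenyl alkene, to give the trans α′-bromo ketone (3S)-2-[(1R,6R)-6-bromo-4-methyl-5-oxocyclohex-3-en-1-yl]-6-methylhepta-1,5-dien-3-yl (2Z)-2-methylbut-2-enoate F2. Displacement with caesium (2Z)-2-methylbut-2-enoate (from 16 and Cs2CO3) in DMF at 0 °C would install the ester with inversion and give 19.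

Step 9 (ligand-controlled Nozaki–Hiyama–Kishi coupling). Facial selectivity at the new carbinol may be poor if ligand control is weak for this unbranched aldehyde. The fallback replaces reagent control by stereoconvergence, sets out from 12 and returns at 17. The coupling would be run without chiral ligand (CrCl2, NiCl2 cat., DMSO, rt) and the two carbinol epimers, which are diastereomers, separated by chromatography. Compound 15 would go through step 10 as before. The epimer (5S)-5-[(3R)-3-hydroxy-6-methylhepta-1,5-dien-2-yl]-2-methylcyclohex-2-en-1-one F3 would be esterified with 16 under Mitsunobu conditions (PPh3, DIAD, toluene), whose inversion gives the same ester 17.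

Step 16 (final Shi epoxidation). The trans chlorohydrin may re-close to the oxirane in the buffered oxidant, or catalyst control at the remote alkene may be insufficient. The fallback replaces direct oxygen transfer by dihydroxylation and cyclodehydration, sets out from 22 and ends at 23. Ligand-accelerated dihydroxylation of the prenyl alkene under neutral conditions (OsO4 cat., (DHQD)2PHAL, N-methylmorpholine N-oxide, acetone–water, 0 °C) should give the (R)-configured diol (3S,5R)-2-[(1R,2S,3S,4S,5S)-5-chloro-3,4-dihydroxy-4-methyl-2-{[(2Z)-2-methylbut-2-enoyl]oxy}cyclohexyl]-5,6-dihydroxy-6-methylhept-1-en-3-yl (2Z)-2-methylbut-2-enoate F4. Mitsunobu cyclodehydration (PPh3, DIAD, THF) would activate the secondary side-chain hydroxyl, which the tertiary one displaces with inversion to give the (S)-oxirane of 23. The ring diol is cis and cannot close in this way.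

Further compounds
F1 | step 12 | (3S)-6-methyl-2-[(1S)-4-methyl-5-[(trimethylsilyl)oxy]cyclohexa-3,5-dien-1-yl]hepta-1,5-dien-3-yl (2Z)-2-methylbut-2-enoate | C=C([C@H](CC=C(C)C)OC(=O)/C(C)=C\C)[C@H]1CC=C(C)C(O[Si](C)(C)C)=C1
F2 | step 12 | (3S)-2-[(1R,6R)-6-bromo-4-methyl-5-oxocyclohex-3-en-1-yl]-6-methylhepta-1,5-dien-3-yl (2Z)-2-methylbut-2-enoate | C=C([C@H](CC=C(C)C)OC(=O)/C(C)=C\C)[C@H]1CC=C(C)C(=O)[C@@H]1Br
F3 | step 9 | (5S)-5-[(3R)-3-hydroxy-6-methylhepta-1,5-dien-2-yl]-2-methylcyclohex-2-en-1-one | C=C([C@@H](CC=C(C)C)O)[C@H]1CC=C(C)C(=O)C1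
F4 | step 16 | (3S,5R)-2-[(1R,2S,3S,4S,5S)-5-chloro-3,4-dihydroxy-4-methyl-2-{[(2Z)-2-methylbut-2-enoyl]oxy}cyclohexyl]-5,6-dihydroxy-6-methylhept-1-en-3-yl (2Z)-2-methylbut-2-enoate | C=C([C@H](C[C@@H](O)C(C)(C)O)OC(=O)/C(C)=C\C)[C@H]1C[C@H](Cl)[C@@](C)(O)[C@@H](O)[C@H]1OC(=O)/C(C)=C\C
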